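Remarks and assumptions. Cembrane numbering is used throughout: C1 is the ring carbon bonded to C15; the ring runs C2 (CH2), C3–C4 (oxirane, C18 methyl on C4), C5, C6=C7, C8 (C19 methyl, OH), C9–C11, C12 (C20 methyl), C13 (OAc), C14 (lactone O); C15 is the α-carbon, C16 the carbonyl and C17 the exocyclic CH2. The target is (1S,3R,4R,6E,8S,12S,13R,14R). (S)-(+)-Linalool is assumed to be bought in high enantiomeric purity.

## Analysis of the target

The target is a cembranolide: a 14-membered carbocycle (C1–C14) whose C1–C14 bond is shared with an α-methylene-γ-butyrolactone (ring atoms O, C16, C15, C1, C14; exocyclic C17H2) in a cis fusion (H1 and H14 on the same face). Its seven stereocentres fall into three groups that are insulated from each other by methylene spacers (C2; C5; C9–C11): the contiguous tetrad C12(CH3)–C13(OAc)–C14(O)–C1 with 12,13-syn, 13,14-syn and 1,14-cis relations, the trans trisubstituted oxirane C3–C4 (formally the epoxide of a 3E olefin), and the tertiary allylic carbinol C8 next to the 6E olefin. No group can relay its configuration to another, so each must come from the chiral pool or from reagent control. The array C13(O)–C14(O)–C1(H)–C15(=C17H2)–C16(=O) is the retron of the addition of a 2-alkoxycarbonylallyl metal to an α-oxygenated aldehyde, and its central bond C1–C14 is a ring bond of both the lactone and the carbocycle; this is the feature the key step exploits. Sensitive groups are the methylene lactone (Michael acceptor, base-labile), the trisubstituted oxirane (opens in aqueous acid and with Lewis acids), the tertiary allylic alcohol (ionises in acid) and the C13 acetate next to an oxygenated carbon (acyl migration). The hard parts are the entropic cost of the 14-membered ring, the joint control of the cis lactone and the 13,14-syn relation, and telling apart three different C=C bonds in the late oxidation.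

## Retrosynthetic reasoning

Target 29 to 28. The two C–O bonds of the oxirane are cut first. The epoxide is the one group that cannot survive the aqueous, mildly acidic medium of the ring closure. The 3E olefin of 28 is the only electron-rich trisubstituted double bond left, so a reagent-controlled electrophilic epoxidation can be the last step. The forward reaction must choose C3=C4 over C6=C7 and C15=C17, and one face of it.

28 to 27. The acetyl C–O bond at C13 is cut. In 27 the C13 hydroxyl is the only secondary one (C8–OH is tertiary), so no protecting group is needed, and a free C13 hydroxyl is exactly what the key step requires.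

27 to 24 (key disconnection). The C1–C14 bond and the lactone C16–O bond are cut together. This opens both rings at once and leaves the acyclic α-hydroxy aldehyde 24, which carries a 2-(bromomethyl)alk-2-enoate. The cut is made here and not at C6=C7 because this is the only ring bond whose formation creates stereocentres (C1 and C14) and the lactone at the same time, and because the neighbouring C13 hydroxyl can steer it through a chelate. The precursor has three stereocentres instead of five and no ring. The forward reaction, a Barbier-type allylation in water followed by lactonisation, must deliver 13,14-syn, 1,14-cis and a 14-membered ring instead of oligomers.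

24 to 23 to 13 + 22. The aldehyde is traced back to the primary alcohol of the 1,2-diol 23. The E-C6=C7 bond of 23 is cut by cross-metathesis into vinyl carbinol 13 and terminal olefin 22. This bond lies between two stereochemical domains and carries no stereocentre; the fully substituted C8 enforces E geometry; the two fragments are of similar size.

13 to 5 + 9. The C11–C12 bond is cut by way of hydroxy acid 11: an organocopper reagent from bromide 5 opens the trans-epoxy carboxylate 9 at C3 with inversion. One reaction creates C12 and brings in C13 and C14 at the right oxidation pattern. All four contiguous stereocentres of the target therefore descend from the single asymmetric epoxidation that gives 7 (from 6), the precursor of 9.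

5 to 1. (S)-Linalool 1 already holds C6–C11, C19 and the C8 stereocentre with its vinyl group. Cleaving its trisubstituted olefin exposes C11 (alcohol 4, bromide 5). C8 is bought, not made.

22 to 21 to 18 + 19, and 18 to 17 to 14. Allylic bromide 22 is the transposed bromide of the Morita–Baylis–Hillman-type alcohol 21, whose C1–C15 bond joins aldehyde 18 and propiolate 19. Aldehyde 18 comes from dienol 17, whose E-trisubstituted C3=C4 olefin with the C18 methyl is set by carboalumination of enyne 14.

## Alternatives that were turned down

Alternative 1: the textbook cut at C6=C7 of the finished chain. The forward key step would be ring-closing metathesis of the open-chain epoxy acetate lactone A1 (the target with the C6=C7 bond replaced by two vinyl groups). It was turned down for three reasons.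
- It forms the one ring bond that carries no stereochemical information. All seven stereocentres and the lactone would still have to be built in the open chain, including an intermolecular version of the allylation used here, so no step is saved.
- The C7 vinyl group sits on the fully substituted C8 and is a slow metathesis partner, and the E geometry of a 14-membered ring is not secured by anything in the substrate. In the open-chain cross-metathesis chosen here E is enforced thermodynamically.
- The methylene lactone, the oxirane and the tertiary allylic alcohol would all be exposed to a ruthenium carbene at high dilution for a long time.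

A variant of this closure is kept only as a fallback.

Alternative 2: ring contraction across C1–C14 by a [2,3]-Wittig rearrangement. A 17-membered allyl propargyl ether A2 (oxygen bridging C14 and C17, triple bond C12≡C13) would be deprotonated at C14 and contract to the 14-membered propargylic alcohol A3 with an isopropenyl group on C1. The step closes the carbocycle and sets C1 and C14, but it leaves both neighbours at the wrong oxidation pattern.
- The C12≡C13 triple bond of A3 would have to become C12(H)(CH3)–C13(H)(OAc). That means carbometalation and then hydroboration or epoxide reduction, with two new stereocentres and no element to control them, in the presence of two other olefins that react under the same conditions.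
- The isopropenyl group would need allylic oxidation at C16 in a molecule with several other allylic positions before the lactone could be closed.
- At least six operations would follow the key step, against two here.

Alternative 3: biomimetic late oxygenation. The 7E-olefin epoxy lactone A4 would be treated with singlet oxygen (Schenck ene reaction) to give the C8 hydroperoxide A5, which is reduced to target 29. This copies the presumed origin of the 8-hydroxy-6E-ene unit and would allow C2–C9 to come from geraniol. It was turned down because the ene reaction has no reagent control.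
- Hydrogen abstraction on the disubstituted side of the C7=C8 olefin can occur from C6 (tertiary C8 hydroperoxide) or from C19 (secondary C7 hydroperoxide with an exocyclic methylene).
- The face of attack at C8 would depend on an unknown macrocycle conformation.
- The hardest remote stereocentre would thus be left to chance in the last step, whereas (S)-linalool supplies it in step 1. Making A4 still needs the same macrocyclisation.

Key step: step 14

## Route

Step 1
Reactants: 1 (S)-(+)-linalool, (3S)-3,7-dimethylocta-1,6-dien-3-ol
Product: 2 triethyl{[(3S)-3,7-dimethylocta-1,6-dien-3-yl]oxy}silane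
Conditions: TESOTf, 2,6-lutidine, CH2Cl2, −78 → 0 °C
Reagents that add atoms: triethylsilyl trifluoromethanesulfonate, CC[Si](CC)(CC)OS(=O)(=O)C(F)(F)F
Why: O-Silylation of the hindered tertiary allylic alcohol needs the silyl triflate; lutidine buffers the acid that would ionise the allylic carbinol, and the ether masks the hydroxyl for the Grignard stage.

Step 2
Reactants: 2 linalool triethylsilyl ether
Product: 4 (4S)-4-methyl-4-(triethylsilyloxy)hex-5-en-1-ol, via aldehyde 3 (not isolated)
Conditions: O3, pyridine, CH2Cl2, −78 °C (Sudan Red 7B end-point); then NaBH4, MeOH, −78 → 0 °C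
Reagents that add atoms: ozone, [O-][O+]=O
Why: Criegee ozonolysis attacks the electron-rich trisubstituted olefin much faster than the vinyl group on the fully substituted silyloxy carbon, and borohydride reduces the aldehyde in the same flask, exposing C11 without touching C8.

Step 3
Reactants: 4 (4S)-4-methyl-4-(triethylsilyloxy)hex-5-en-1-ol
Product: 5 {[(3S)-6-bromo-3-methylhex-1-en-3-yl]oxy}triethylsilane
Conditions: CBr4, PPh3, 2,6-lutidine, CH2Cl2, 0 °C
Reagents that add atoms: tetrabromomethane, BrC(Br)(Br)Br
Why: Appel bromination of the primary alcohol under neutral conditions spares the silyl ether and the vinyl group.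

Step 4
Reactants: 6 (2E)-but-2-en-1-ol
Product: 7 [(2S,3S)-3-methyloxiran-2-yl]methanol
Conditions: Ti(OiPr)4 (cat.), L-(+)-diethyl tartrate (cat.), t-BuOOH, 4 Å MS, CH2Cl2, −20 °C
Reagents that add atoms: tert-butyl hydroperoxide, CC(C)(C)OO
Why: Sharpless asymmetric epoxidation; the L-(+)-tartrate complex delivers oxygen to the face that gives the (2S,3S)-epoxy alcohol, and this single reagent-controlled epoxide is the source of C12 and C13 and, through them, of C14 and C1.

Step 5
Reactants: 7 [(2S,3S)-3-methyloxiran-2-yl]methanol
Product: 9 lithium (2R,3S)-3-methyloxirane-2-carboxylate, via epoxy acid 8 (not isolated)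
Conditions: RuCl3·xH2O (cat.), NaIO4, CCl4/MeCN/H2O, 0 °C → rt; then LiOH (1.0 equiv), H2O, freeze-dry
Reagents that add atoms: sodium periodate, [Na+].[O-]I(=O)(=O)=O; water, O; lithium hydroxide, [Li+].[OH-]
Why: Ruthenium tetroxide generated in situ oxidises the primary alcohol to the acid without opening the oxirane or touching its stereocentres; isolation as the lithium salt means no organometallic is spent on deprotonation in step 6.

Step 6
Reactants: 5 {[(3S)-6-bromo-3-methylhex-1-en-3-yl]oxy}triethylsilane; 9 lithium (2R,3S)-3-methyloxirane-2-carboxylate
Product: 11 (2R,3S,7S)-2-hydroxy-3,7-dimethyl-7-(triethylsilyloxy)non-8-enoic acid, via Grignard reagent 10 (not isolated)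
Conditions: Mg, THF, rt; then 9, CuBr·SMe2 (cat.), THF, −30 → 0 °C; cold 1 M HCl
Reagents that add atoms: none
Why: Grignard formation followed by copper-catalysed SN2 opening of the epoxy carboxylate; the carboxylate shields C2 electrostatically, so the organocopper attacks C3 with inversion, which makes C12 (S) and the 12,13-syn relation while C13 (R) is retained from the epoxide.

Step 7
Reactants: 11 (2R,3S,7S)-2-hydroxy-3,7-dimethyl-7-(triethylsilyloxy)non-8-enoic acid
Product: 13 (2R,3S,7S)-3,7-dimethylnon-8-ene-1,2,7-triol, via diol silyl ether 12 (not isolated)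
Conditions: LiAlH4, THF, 0 → 40 °C; aq. potassium sodium tartrate; then TBAF, THF, rt
Reagents that add atoms: none
Why: Hydride reduction of the carboxylate to the primary alcohol and fluoride desilylation; neither touches a stereocentre or the isolated vinyl group, and the free C8 hydroxyl is wanted for the metathesis.

Step 8
Reactants: 14 pent-1-en-4-yne
Product: 17 (3E)-4-methylhepta-3,6-dien-1-ol, via alkenylalane 15 (not isolated), via lithium alanate 16 (not isolated)
Conditions: AlMe3, Cp2ZrCl2 (cat.), CH2Cl2, 0 °C → rt; then n-BuLi, THF/hexane, −78 °C; oxirane, −78 → 0 °C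
Reagents that add atoms: trimethylaluminium, C[Al](C)C; oxirane, C1CO1
Why: Zirconium-catalysed carboalumination (Negishi) adds methyl and aluminium syn across the terminal alkyne, which fixes the E geometry of C3=C4 with the C18 methyl on C4; the alanate opens oxirane with retention at the sp2 carbon, and the isolated terminal olefin does not react.

Step 9
Reactants: 17 (3E)-4-methylhepta-3,6-dien-1-ol
Product: 18 (3E)-4-methylhepta-3,6-dienal
Conditions: Dess–Martin periodinane, NaHCO3, CH2Cl2, 0 °C; used at once
Reagents that add atoms: none
Why: Buffered Dess–Martin oxidation gives the β,γ-unsaturated aldehyde without acid or base that would move the olefin into conjugation.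

Step 10
Reactants: 18 (3E)-4-methylhepta-3,6-dienal; 19 methyl prop-2-ynoate
Product: 21 methyl (5E)-3-hydroxy-6-methyl-2-methylidenenona-5,8-dienoate (racemic carbinol), via vinylalane 20 (not isolated)
Conditions: 19, i-Bu2AlH, N-methylmorpholine N-oxide, THF, 0 °C; then 18, 0 °C → rt
Reagents that add atoms: none
Why: Hydroalumination of the propiolate gives the α-aluminoacrylate, which adds 1,2 to the aldehyde (vinylalumination) and forms the C1–C15 bond of a Morita–Baylis–Hillman-type adduct without the amine catalyst that would isomerise the skipped enal; the new carbinol centre becomes sp2 in step 11.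

Step 11
Reactants: 21 methyl (5E)-3-hydroxy-6-methyl-2-methylidenenona-5,8-dienoate
Product: 22 methyl (2Z,5E)-2-(bromomethyl)-6-methylnona-2,5,8-trienoate
Conditions: NBS, Me2S, CH2Cl2, 0 °C → rt
Reagents that add atoms: N-bromosuccinimide, O=C1CCC(=O)N1Br
Why: Corey–Kim-type activation of the allylic alcohol and SN2′ return of bromide gives the thermodynamically preferred (Z)-2-(bromomethyl)enoate; regio- or geometric isomers would serve equally in step 14.

Step 12
Reactants: 13 (2R,3S,7S)-3,7-dimethylnon-8-ene-1,2,7-triol; 22 methyl (2Z,5E)-2-(bromomethyl)-6-methylnona-2,5,8-trienoate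
Product: 23 methyl (2Z,5E,8E,10S,14S,15R)-2-(bromomethyl)-10,15,16-trihydroxy-6,10,14-trimethylhexadeca-2,5,8-trienoate
Conditions: second-generation Hoveyda–Grubbs catalyst (cat.), 1,4-benzoquinone (cat.), CH2Cl2, 40 °C, 22 in excess
Reagents that add atoms: none
Why: Olefin cross-metathesis joins the two terminal olefins into C6=C7; the vinyl carbinol cannot homodimerise and its fully substituted neighbour enforces E, the two trisubstituted olefins of 22 are inert, and benzoquinone suppresses migration of the skipped diene.

Step 13
Reactants: 23 seco triol bromide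
Product: 24 methyl (2Z,5E,8E,10S,14S,15R)-2-(bromomethyl)-10,15-dihydroxy-6,10,14-trimethyl-16-oxohexadeca-2,5,8-trienoate
Conditions: TEMPO (cat.), PhI(OAc)2, CH2Cl2, 0 °C → rt; crude used directly
Reagents that add atoms: none
Why: The oxoammonium oxidation is selective for the primary carbinol over the secondary and tertiary ones, the α-hydroxy aldehyde is protected from further oxidation as its hemiacetal dimer, and the neutral medium leaves the allylic bromide and the C13 configuration alone.

Step 14
Reactants: 24 α-hydroxy aldehyde bromide
Product: 27 (1S,3E,6E,8S,12S,13R,14R)-8,13-dihydroxycembra-3,6,15(17)-trien-16,14-olide, via allylindium species 25 (not isolated), via hydroxy ester 26 (not isolated)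
Conditions: indium powder, THF/H2O (1:1), syringe-pump addition of 24 (final ca. 2 mM), 25 °C; then PPTS (cat.), CH2Cl2, rt
Reagents that add atoms: none
Why: Indium inserts into the allylic C–Br bond to give allylindium 25, whose 1,3-metal shift equilibrates geometric and regio-isomers to the form with C2 cis to CH2–indium (A(1,3) strain against the ester), so every isomer of the bromide is funnelled into one reagent; this is a Barbier-type carbonyl allylation, closest to indium additions of 2-(bromomethyl)alk-2-enoates to free α-hydroxy aldehydes in water and to chromium- or zinc-mediated allylations that close 14-membered cembranoid rings. Trivalent indium tolerates water and the three free hydroxyls, bridges the C13 hydroxyl and the C14 carbonyl oxygen, and bonds through the γ-carbon C1 in a six-membered chair transition state (SE2′). The carbocycle closes by a 14-exo-trig addition to the aldehyde (C1–C14), and the lactone then closes by a 5-exo-trig acyl substitution of O14 on the C16 ester under PPTS. C14 is controlled by C13 through the Cram chelate: attack on the aldehyde face anti to the C12 branch gives the 13,14-syn diol, that is 14R. C1 is controlled by the chair: with C2 axial and the C13 chain equatorial the adduct is syn, which is the cis-fused lactone, that is 1S. The step needs γ- over α-attack, chelate over Felkin–Anh control, syn over anti addition, and ring closure over oligomerisation and protonolysis; these rest on the intrinsic SE2′ preference of allylindium reagents, the unprotected α-hydroxyl, the trisubstituted geometry of the allyl unit, and slow addition together with the two E olefins that stiffen the tether. The five-membered lactone at O14 is preferred over a six-membered one at O13 both kinetically and thermodynamically.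

Step 15
Reactants: 27 lactone diol
Product: 28 (1S,3E,6E,8S,12S,13R,14R)-13-acetoxy-8-hydroxycembra-3,6,15(17)-trien-16,14-olide
Conditions: Ac2O, pyridine, DMAP (cat.), CH2Cl2, 0 °C
Reagents that add atoms: acetic anhydride, CC(=O)OC(C)=O
Why: Nucleophile-catalysed acylation of the only secondary hydroxyl; the tertiary allylic C8 hydroxyl does not react at 0 °C.

Step 16
Reactants: 28 triene acetate
Product: 29 (1S,3R,4R,6E,8S,12S,13R,14R)-13-acetoxy-3,4-epoxy-8-hydroxycembra-6,15(17)-dien-16,14-olide (target)
Conditions: D-fructose-derived Shi ketone (1–3 equiv), KHSO5 (as 2KHSO5·KHSO4·K2SO4), NaHCO3, MeCN/aq. Na2EDTA, 0 °C, pH 7–8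
Reagents that add atoms: potassium peroxymonosulfate, [K+].[O-]S(=O)(=O)OO
Why: Shi epoxidation; the chiral dioxirane reacts through a spiro transition state with the electron-rich E-trisubstituted C3=C4 olefin to give the (3R,4R)-oxirane, while the disubstituted C6=C7 next to the fully substituted C8 is slower and the electron-poor methylene lactone is inert to the electrophilic oxidant; the near-neutral protocol protects lactone and acetate.

## Compound list

1 | (S)-(+)-linalool, (3S)-3,7-dimethylocta-1,6-dien-3-ol | CC(C)=CCC[C@](C)(O)C=C | starting material
2 | triethyl{[(3S)-3,7-dimethylocta-1,6-dien-3-yl]oxy}silane | CC(C)=CCC[C@](C)(O[Si](CC)(CC)CC)C=C | intermediate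
3 | (4S)-4-methyl-4-(triethylsilyloxy)hex-5-enal | O=CCC[C@](C)(O[Si](CC)(CC)CC)C=C | intermediate
4 | (4S)-4-methyl-4-(triethylsilyloxy)hex-5-en-1-ol | OCCC[C@](C)(O[Si](CC)(CC)CC)C=C | intermediate
5 | {[(3S)-6-bromo-3-methylhex-1-en-3-yl]oxy}triethylsilane | BrCCC[C@](C)(O[Si](CC)(CC)CC)C=C | intermediate
6 | (2E)-but-2-en-1-ol | C/C=C/CO | starting material
7 | [(2S,3S)-3-methyloxiran-2-yl]methanol | C[C@@H]1O[C@H]1CO | intermediate
8 | (2R,3S)-3-methyloxirane-2-carboxylic acid | C[C@@H]1O[C@H]1C(=O)O | intermediate
9 | lithium (2R,3S)-3-methyloxirane-2-carboxylate | C[C@@H]1O[C@H]1C(=O)[O-].[Li+] | intermediate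
10 | bromo[(4S)-4-methyl-4-(triethylsilyloxy)hex-5-en-1-yl]magnesium | Br[Mg]CCC[C@](C)(O[Si](CC)(CC)CC)C=C | intermediate
11 | (2R,3S,7S)-2-hydroxy-3,7-dimethyl-7-(triethylsilyloxy)non-8-enoic acid | OC(=O)[C@H](O)[C@@H](C)CCC[C@](C)(O[Si](CC)(CC)CC)C=C | intermediate
12 | (2R,3S,7S)-3,7-dimethyl-7-(triethylsilyloxy)non-8-ene-1,2-diol | OC[C@H](O)[C@@H](C)CCC[C@](C)(O[Si](CC)(CC)CC)C=C | intermediate
13 | (2R,3S,7S)-3,7-dimethylnon-8-ene-1,2,7-triol | OC[C@H](O)[C@@H](C)CCC[C@](C)(O)C=C | intermediate
14 | pent-1-en-4-yne | C#CCC=C | starting material
15 | dimethyl[(1E)-2-methylpenta-1,4-dien-1-yl]alumane | C[Al](C)/C=C(\C)CC=C | intermediate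
16 | lithium butyl(dimethyl)[(1E)-2-methylpenta-1,4-dien-1-yl]aluminate | [Li+].CCCC[Al-](C)(C)/C=C(\C)CC=C | intermediate
17 | (3E)-4-methylhepta-3,6-dien-1-ol | OCC/C=C(\C)CC=C | intermediate
18 | (3E)-4-methylhepta-3,6-dienal | O=CC/C=C(\C)CC=C | intermediate
19 | methyl prop-2-ynoate | C#CC(=O)OC | starting material
20 | [1-(methoxycarbonyl)ethenyl]bis(2-methylpropyl)alumane | C=C(C(=O)OC)[Al](CC(C)C)CC(C)C | intermediate
21 | methyl (5E)-3-hydroxy-6-methyl-2-methylidenenona-5,8-dienoate (racemic at C3) | COC(=O)C(=C)C(O)C/C=C(\C)CC=C | intermediate
22 | methyl (2Z,5E)-2-(bromomethyl)-6-methylnona-2,5,8-trienoate | BrC/C(C(=O)OC)=C\C/C=C(\C)CC=C | intermediate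
23 | methyl (2Z,5E,8E,10S,14S,15R)-2-(bromomethyl)-10,15,16-trihydroxy-6,10,14-trimethylhexadeca-2,5,8-trienoate | OC[C@H](O)[C@@H](C)CCC[C@](C)(O)/C=C/C/C(C)=C/C/C=C(\CBr)C(=O)OC | intermediate
24 | methyl (2Z,5E,8E,10S,14S,15R)-2-(bromomethyl)-10,15-dihydroxy-6,10,14-trimethyl-16-oxohexadeca-2,5,8-trienoate | O=C[C@H](O)[C@@H](C)CCC[C@](C)(O)/C=C/C/C(C)=C/C/C=C(\CBr)C(=O)OC | intermediate
25 | allylindium dibromide derived from 24 (indium in place of bromine on C17) | O=C[C@H](O)[C@@H](C)CCC[C@](C)(O)/C=C/C/C(C)=C/C/C=C(\C[In](Br)Br)C(=O)OC | intermediate
26 | methyl 2-[(1S,2R,3R,4S,8S,9E,12E)-2,3,8-trihydroxy-4,8,12-trimethylcyclotetradeca-9,12-dien-1-yl]prop-2-enoate | COC(=O)C(=C)[C@H]1[C@@H](O)[C@H](O)[C@@H](C)CCC[C@](C)(O)/C=C/C/C(C)=C/C1 | intermediate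
27 | (1S,3E,6E,8S,12S,13R,14R)-8,13-dihydroxycembra-3,6,15(17)-trien-16,14-olide | C=C1C(=O)O[C@H]2[C@H](O)[C@@H](C)CCC[C@](C)(O)/C=C/C/C(C)=C/C[C@@H]12 | intermediate
28 | (1S,3E,6E,8S,12S,13R,14R)-13-acetoxy-8-hydroxycembra-3,6,15(17)-trien-16,14-olide | C=C1C(=O)O[C@H]2[C@H](OC(C)=O)[C@@H](C)CCC[C@](C)(O)/C=C/C/C(C)=C/C[C@@H]12 | intermediate
29 | (1S,3R,4R,6E,8S,12S,13R,14R)-13-acetoxy-3,4-epoxy-8-hydroxycembra-6,15(17)-dien-16,14-olide | C=C1C(=O)O[C@H]2[C@H](OC(C)=O)[C@@H](C)CCC[C@](C)(O)/C=C/C[C@@]3(C)O[C@@H]3C[C@@H]12 | target

## Step count and least certain steps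

Total: 16 steps. Longest linear sequence: 10 steps (1, 2, 3, 6, 7, 12, 13, 14, 15, 16, from linalool 1). The branch from 14 joins at step 12 after four steps, and the branch from 6 joins at step 6 after two.

Step 14 (key step). Three processes can spoil it:
- protonolysis of the allylindium by water before the slow ring closure;
- intermolecular coupling leading to oligomers;
- erosion of chelate control at C14.

Lactonisation at O13 is a smaller risk. The fallback turns the ring closure into a metathesis; it sets out from triol 13 and bromide 22 and comes back at lactone 27. Triol 13 is oxidised (TEMPO, PhI(OAc)2) to (2R,3S,7S)-2,7-dihydroxy-3,7-dimethylnon-8-enal F1. F1 and 22 are coupled with indium powder in THF/H2O at ordinary concentration, the bimolecular form of the reaction for which the three-centre stereocontrol is established, to give the open-chain hydroxy ester F2. F2 is lactonised with PPTS to the open-chain butyrolactone F3. Ring-closing metathesis of F3 (second-generation Grubbs catalyst, toluene, high dilution) between the two vinyl groups gives 27. The E-C3=C4 bond rules out the only competing closure, onto C17, because that ring would be seven-membered with a trans olefin.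

Step 16. The chiral dioxirane may be mismatched with the facial bias that the macrocycle conformation imposes on C3=C4, which would lower facial selectivity. Oxidation at C6=C7 or base-induced attack on the methylene lactone may also compete. The fallback epoxidises before the ring exists; it sets out from 13 and 22, follows the step 14 fallback as far as F3, and comes back at target 29. Shi epoxidation of the open-chain butyrolactone F3, where no ring conformation competes with the catalyst, gives the open-chain epoxide F4. Ring-closing metathesis gives the macrocyclic epoxy diol F5, and acetylation of the C13 hydroxyl gives 29.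

Step 13. Oxidation may go beyond the aldehyde or cleave the glycol, the secondary carbinol may be oxidised, and C13 may epimerise through the enediol of the α-hydroxy aldehyde. The fallback avoids a free diol during oxidation; it sets out from 23 and comes back at 24. Per-silylation (TESOTf, 2,6-lutidine) gives the tris(triethylsilyl) ether F6. Swern oxidation with a hindered amine base, which cleaves and oxidises a primary triethylsilyl ether selectively, gives the bis(silyl) aldehyde F7. HF·pyridine, safe here because no oxirane is present, releases 24.

Step 12. Cross-metathesis at the hindered vinyl carbinol may be slow, so that 22 is consumed by homodimerisation or by migration of its skipped diene. The fallback makes the metathesis intramolecular by running the Barbier coupling first, exactly as in the step 14 fallback; it sets out from 13 and 22, comes back at 27, and makes no compound beyond those named there.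

## Further compounds

F1 | step 14 | (2R,3S,7S)-2,7-dihydroxy-3,7-dimethylnon-8-enal | O=C[C@H](O)[C@@H](C)CCC[C@](C)(O)C=C
F2 | step 14 | methyl (3S,4R,5R,6S,10S)-4,5,10-trihydroxy-6,10-dimethyl-2-methylidene-3-[(2E)-3-methylhexa-2,5-dien-1-yl]dodec-11-enoate | COC(=O)C(=C)[C@H](C/C=C(\C)CC=C)[C@@H](O)[C@H](O)[C@@H](C)CCC[C@](C)(O)C=C
F3 | step 14 | (4S,5R)-5-[(1R,2S,6S)-1,6-dihydroxy-2,6-dimethyloct-7-en-1-yl]-3-methylidene-4-[(2E)-3-methylhexa-2,5-dien-1-yl]oxolan-2-one | C=C1C(=O)O[C@@H]([C@H](O)[C@@H](C)CCC[C@](C)(O)C=C)[C@H]1C/C=C(\C)CC=C
F4 | step 16 | (4S,5R)-5-[(1R,2S,6S)-1,6-dihydroxy-2,6-dimethyloct-7-en-1-yl]-3-methylidene-4-{[(2R,3R)-3-methyl-3-(prop-2-en-1-yl)oxiran-2-yl]methyl}oxolan-2-one | C=C1C(=O)O[C@@H]([C@H](O)[C@@H](C)CCC[C@](C)(O)C=C)[C@H]1C[C@H]2O[C@]2(C)CC=C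
F5 | step 16 | (1S,3R,4R,6E,8S,12S,13R,14R)-3,4-epoxy-8,13-dihydroxycembra-6,15(17)-dien-16,14-olide | C=C1C(=O)O[C@H]2[C@H](O)[C@@H](C)CCC[C@](C)(O)/C=C/C[C@@]3(C)O[C@@H]3C[C@@H]12
F6 | step 13 | methyl (2Z,5E,8E,10S,14S,15R)-2-(bromomethyl)-6,10,14-trimethyl-10,15,16-tris(triethylsilyloxy)hexadeca-2,5,8-trienoate | CC[Si](CC)(CC)OC[C@H](O[Si](CC)(CC)CC)[C@@H](C)CCC[C@](C)(O[Si](CC)(CC)CC)/C=C/C/C(C)=C/C/C=C(\CBr)C(=O)OC
F7 | step 13 | methyl (2Z,5E,8E,10S,14S,15R)-2-(bromomethyl)-6,10,14-trimethyl-16-oxo-10,15-bis(triethylsilyloxy)hexadeca-2,5,8-trienoate | O=C[C@H](O[Si](CC)(CC)CC)[C@@H](C)CCC[C@](C)(O[Si](CC)(CC)CC)/C=C/C/C(C)=C/C/C=C(\CBr)C(=O)OC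
F0 | step 12 | none | none
A1 | alternative 1 | (1R,2S,6S)-6-hydroxy-2,6-dimethyl-1-[(2R,3S)-4-methylidene-3-{[(2R,3R)-3-methyl-3-(prop-2-en-1-yl)oxiran-2-yl]methyl}-5-oxooxolan-2-yl]oct-7-en-1-yl acetate | C=C1C(=O)O[C@@H]([C@H](OC(C)=O)[C@@H](C)CCC[C@](C)(O)C=C)[C@H]1C[C@H]2O[C@]2(C)CC=C
A2 | alternative 2 | (3E,6E,9E,11S)-3,7,11-trimethyl-11-(triethylsilyloxy)-1-oxacycloheptadeca-3,6,9-trien-15-yne | O1C/C(C)=C/C/C=C(\C)C/C=C/[C@@](C)(O[Si](CC)(CC)CC)CCCC#CC1
A3 | alternative 2 | (1S,3E,6E,8S,14R)-8-(triethylsilyloxy)cembra-3,6,15-trien-12-yn-14-ol | CC(=C)[C@@H]1C/C=C(\C)C/C=C/[C@@](C)(O[Si](CC)(CC)CC)CCCC#C[C@@H]1O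
A4 | alternative 3 | (1S,3R,4R,7E,12S,13R,14R)-13-acetoxy-3,4-epoxycembra-7,15(17)-dien-16,14-olide | C=C1C(=O)O[C@H]2[C@H](OC(C)=O)[C@@H](C)CCC/C(C)=C/CC[C@@]3(C)O[C@@H]3C[C@@H]12
A5 | alternative 3 | (1S,3R,4R,6E,8S,12S,13R,14R)-13-acetoxy-3,4-epoxy-8-hydroperoxycembra-6,15(17)-dien-16,14-olide | C=C1C(=O)O[C@H]2[C@H](OC(C)=O)[C@@H](C)CCC[C@](C)(OO)/C=C/C[C@@]3(C)O[C@@H]3C[C@@H]12
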